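**Retrosynthetic overview**

1. No indole synthesis is needed: the benzene and pyrrole rings are bought intact as 3-acetylindole (1), whose acetyl group already supplies pyrimidine C4 and C5.
2. The two C–Br bonds are made first, by electrophilic dibromination of 1 to ketone 2; the 3-acyl group directs bromine to C5 and C6.
3. Key disconnection: pyrimidine N1–C6 and N3–C4 (two C–N bonds) to guanidine (used as its hydrochloride 3) and a three-carbon 1,3-dielectrophile, the chlorovinyl iminium salt 4. Salt 4 is made in the same flask from 2 and the formyl carbon of DMF.
4. Ring order: indole present from the start; the 2-aminopyrimidine ring is closed last to give Meridianin F (5).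

Assumption: the target has no stereocentre and no stereogenic double bond, so it is a single achiral compound and no stereocontrol is needed.

**Route**

Step 1
Reactants: 1 3-acetylindole (1-(1H-indol-3-yl)ethan-1-one)
Product: 2 1-(5,6-dibromo-1H-indol-3-yl)ethan-1-one
Conditions: Br2 (2.2 equiv), AcOH, rt, 16 h, dark; product filtered off
Reagents that add atoms: bromine BrBr
Why: Electrophilic aromatic bromination (SEAr): the 3-acyl group turns the pyrrole ring into a deactivated vinylogous amide, so Br2 attacks the benzo ring at C5 (para to N1 through C7a) and C6 (para to C3a), the 5,6-pattern established for indole-3-carboxylates under these conditions; no stereocentre is formed.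

Step 2
Reactants: 2 1-(5,6-dibromo-1H-indol-3-yl)ethan-1-one; 3 guanidine hydrochloride
Product: 5 Meridianin F (4-(5,6-dibromo-1H-indol-3-yl)pyrimidin-2-amine), via chlorovinyl iminium chloride 4 (not isolated)
Conditions: (COCl)2 (3 equiv), DMF, 0 °C, 20 min; then 2, 60 °C, 3 h; then 3 (3 equiv), K2CO3 (6 equiv), 100 °C, 12 h; H2O work-up
Reagents that add atoms: N,N-dimethylformamide CN(C)C=O (its formyl carbon becomes pyrimidine C6)
Why: Proposed new method: a one-flask interrupted Vilsmeier–Haack–Arnold haloformylation / guanidine [3+3] annulation on an N–H-free 3-acetylindole, not to my knowledge shown on this substrate class or with guanidine intercepting the iminium salt directly; the vinylogous-amide carbonyl oxygen is unusually nucleophilic, so the chloroiminium ion replaces it by chloride while the methyl carbon is formylated to give salt 4, and guanidine then forms N1–C6 by transamination of the iminium carbon (loss of Me2NH) and N3–C4 by intramolecular addition–elimination (SNV) at the C–Cl carbon, which gives the aromatic 2-aminopyrimidine with no dehydration or oxidation step; guanidine also cleaves any transient N1-formamidinium or N1-formyl group, and the aryl bromides are inert because no metal or reductant is present; closest known reaction types are the Vilsmeier–Haack–Arnold chloroformylation of aryl methyl ketones to β-chlorovinyl aldehydes and the condensation of β-chlorovinyl aldehydes or vinamidinium salts with amidines to pyrimidines; no stereocentre is formed.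

**Compound list**

1 | 3-acetylindole (1-(1H-indol-3-yl)ethan-1-one) | CC(=O)c1c[nH]c2ccccc12 | starting material
2 | 1-(5,6-dibromo-1H-indol-3-yl)ethan-1-one | CC(=O)c1c[nH]c2cc(Br)c(Br)cc12 | intermediate
3 | guanidine hydrochloride | NC(N)=N.Cl | starting material
4 | (Z)-N-[3-chloro-3-(5,6-dibromo-1H-indol-3-yl)prop-2-en-1-ylidene]-N-methylmethanaminium chloride | C[N+](C)=C/C=C(\Cl)c1c[nH]c2cc(Br)c(Br)cc12.[Cl-] | intermediate
5 | Meridianin F (4-(5,6-dibromo-1H-indol-3-yl)pyrimidin-2-amine) | Nc1nccc(-c2c[nH]c3cc(Br)c(Br)cc23)n1 | target

**Summary**

Total step count: 2. Longest linear sequence: 2.

Steps most likely to fail (the route has only two steps, so both are ranked and a third cannot be named):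

1. Step 2 (the proposed new step). Risks are N1-formylation or oligomerisation of the electron-rich chlorovinyl indole species under the Vilsmeier conditions, over-formylation of the methyl group, and sluggish aminolysis once K2CO3 deprotonates the indole N–H of 4 to a less electrophilic neutral merocyanine. Fallback with known chemistry: it sets out from 2 and comes back to the route at 5. Ketone 2 is heated with tert-butoxybis(dimethylamino)methane in DMF at 100 °C to give (E)-1-(5,6-dibromo-1H-indol-3-yl)-3-(dimethylamino)prop-2-en-1-one F1. This reagent carries no transferable O-methyl group, so the indole N–H is not alkylated. F1 is then condensed with guanidine hydrochloride 3 and K2CO3 in 2-methoxyethanol at reflux, the classical enaminone–guanidine aminopyrimidine synthesis, to give 5. This replaces the haloiminium dielectrophile by an isolated enaminone and adds one step.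

2. Step 1. The risk is competing acid-catalysed bromination of the acetyl CH3 group next to ring bromination, which would give mixtures that are hard to separate. Fallback: it sets out from 1 and comes back to the route at 2. Instead of avoiding side-chain bromination, 1 is deliberately over-brominated (Br2, 3.3 equiv, AcOH, 40 °C) to the single tribromide 2-bromo-1-(5,6-dibromo-1H-indol-3-yl)ethan-1-one F2. The α-bromine is then removed chemoselectively with zinc dust in AcOH at rt (reduction of an α-halo ketone through its zinc enolate; aryl C–Br bonds are untouched), which returns 2.

**Further compounds**

F1 | step 2 | (E)-1-(5,6-dibromo-1H-indol-3-yl)-3-(dimethylamino)prop-2-en-1-one | CN(C)/C=C/C(=O)c1c[nH]c2cc(Br)c(Br)cc12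
F2 | step 1 | 2-bromo-1-(5,6-dibromo-1H-indol-3-yl)ethan-1-one | O=C(CBr)c1c[nH]c2cc(Br)c(Br)cc12
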